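The earlier runs and the new flask are simulated on assumed constants; noise was put on by code.

1.3 µM of impurity stood against 6.00 µM of enzyme in the flask, so I reckoned with the enzyme left rather than with the enzyme spent.

common to all: substrate 0.050 M; impurity 1.3 µM

|  | enzyme | remark |
|---|---|---|
| delta | 0.017 mol% | run made earlier |
| epsilon | 0.026 mol% | run made earlier |
| flask | 0.012 mol% |  |

- delta (time / h: target / %): 0.417: 73.8; 0.833: 76.2; 1.33: 75.2; 1.50: 76.0; 2.00: 75.7; 2.50: 75.5; 3.00: 76.1
- epsilon (time / h: target / %): 0.417: 83.1; 0.833: 83.6; 1.33: 83.5; 1.50: 83.5; 2.00: 83.2; 2.50: 83.5; 3.00: 83.0

(readings scatter by 0.3 percentage points)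

- apparent order in enzyme when 30% of the substrate are converted (percent change of the rate of making target for one percent more enzyme charged)

- reactions considered so far: substrate + enzyme -> target + enzyme; substrate -> uncatalysed product; enzyme + impurity -> spent catalyst

Delta levelled off at 75.8% target and epsilon at 83.3%, and I took the remainder as uncatalysed product. Target over uncatalysed product, a selectivity factor, was therefore 3.13 in delta and 5.00 in epsilon. I assumed that this factor follows the working enzyme, since the uncatalysed step uses none. Its ratio, 1.60, exceeded the charged ratio of 1.53, and a fixed loss of enzyme would produce such an excess. Solving for that loss gave 0.986 µM, a reading subject to the scatter and below the impurity charged.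

At 30% conversion the substrate is the same for any enzyme loading at this substrate charge, so I let the rate follow [enzyme] charged minus that loss, assuming the loss was complete by then. The apparent order is then the reciprocal of the fraction of enzyme left, which for the flask I put at 83.6%, so I expected 1.20. The forecast gave 1.1, lower than my figure, on the view that “poisoning occurs on roughly the reaction timescale”.

The flask gave 1.2.

    substrate + enzyme → target + enzyme, rate k1*[substrate]*[enzyme]/(1 + ([substrate]/Km1) + ([target]/Kp1)) (0.0950 M, 0.0790 M, k = 410 /M/s)
    substrate → uncatalysed product (k = 6.30 × 10⁻⁴ /s)
    enzyme + impurity → spent catalyst (k = 87000 /M/s)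

When 30% of the substrate was converted, at 0.0519 h, 21.7% of the catalyst in the flask was spent catalyst. The fraction of enzyme left at that moment was therefore 78.3%, against the 83.6% I had estimated from the plateaux, and the reciprocal of that fraction is 1.28, higher than the 1.2 of the flask.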